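**Plan**

1. Retrosynthesis: both 2-aminoimidazoles are cut to α-amino ketones plus cyanamide and further back to acetyl groups; both pyrrole amides are cut at N–C(O) and the CH2N arms are taken back to esters. This leaves an all-trans 3,4-diacetylcyclobutane-1,2-diester with the ketones as ketals.
2. The cyclobutane bond between the two ester-bearing carbons (the future CH–CH2N carbons) is cut with insertion of a nitrogen atom. The precursor is a pyrrolidine-2,5-dicarboxylate, and loss of N2 from its 1,1-diazene closes the four-membered ring (ring contraction).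
3. Feature used: each of these two ring carbons carries a carboxyl-level carbon, so both are α-amino-ester carbons that become ester-stabilised radical ends. The C–N–C unit plus the C3–C4 pair bearing the two acetyl groups is the product pattern of a [3+2] cycloaddition of a glycine-derived azomethine ylide with (E)-hex-3-ene-2,5-dione.
4. Forward order: imine → pyrrolidine (temporary five-membered ring) → ketals → cyclobutane by N2 extrusion → epimerisation to all-trans → CH2OH → CH2N3 → bis-amide → diketone → bis(α-amino ketone) → both imidazole rings last.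
5. Stereochemistry: the trans C3/C4 pair comes from the E-alkene, its absolute sense from the chiral copper catalyst. The ester-bearing carbons pass through the contraction with retention, and one of them is then equilibrated by base into the all-trans isomer. No later step touches the four ring centres.

Key step: step 4

Assumption: the enantiomer of DTBM-Segphos that delivers the (3R,4R) adduct in step 2 is fixed in a pilot run, and the route is written for it.

**Route**

Step 1
Reactants: 1 glycine ethyl ester hydrochloride; 2 ethyl glyoxylate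
Product: 3 ethyl (E)-2-[(2-ethoxy-2-oxoethylidene)amino]acetate
Conditions: Et3N (1.0 equiv), MgSO4, CH2Cl2, 0 → 23 °C; filtered, concentrated, used crude
Reagents that add atoms: none
Why: Imine formation between a primary amine and the very electrophilic glyoxylate aldehyde, with MgSO4 removing the water; the α-imino ester is used at once because it is prone to hydrolysis and self-addition.

Step 2
Reactants: 3 ethyl (E)-2-[(2-ethoxy-2-oxoethylidene)amino]acetate; 4 (E)-hex-3-ene-2,5-dione
Product: 5 diethyl (2R,3R,4R,5S)-3,4-diacetylpyrrolidine-2,5-dicarboxylate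
Conditions: Cu(CH3CN)4PF6 (5 mol %), DTBM-Segphos (5.5 mol %, the enantiomer that gives the (3R,4R) adduct), Et3N (15 mol %), THF, −20 °C
Reagents that add atoms: none
Why: Catalytic asymmetric 1,3-dipolar cycloaddition of a metal-bound azomethine ylide: the N,O-chelated W-shaped ylide adds suprafacially to the E-enedione, so 2,5-cis follows from the ylide geometry and 3,4-trans from the alkene geometry (for this symmetrical pair only one relative configuration is possible), while the ligand-controlled choice between the two enantiomeric orientations of the enedione on the ylide should set the absolute configuration at C3 and C4.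

Step 3
Reactants: 5 diethyl (2R,3R,4R,5S)-3,4-diacetylpyrrolidine-2,5-dicarboxylate
Product: 6 diethyl (2R,3R,4R,5S)-3,4-bis(2-methyl-1,3-dioxolan-2-yl)pyrrolidine-2,5-dicarboxylate
Conditions: TfOH (1.05 equiv), CH2Cl2, −78 °C; then TMSOCH2CH2OTMS (4 equiv), TMSOTf (0.2 equiv), −78 → −20 °C; then pyridine, aq. NaHCO3
Reagents that add atoms: 1,2-bis(trimethylsilyloxy)ethane C[Si](C)(C)OCCO[Si](C)(C)C
Why: Silyl-triflate-catalysed acetalisation with the bis-silyl ether of ethylene glycol runs at low temperature on the N-protonated substrate, so that acid-promoted furan formation of the 1,4-diketone (Paal–Knorr type) and retro-Mannich opening of the β-amino ketone should not compete; no stereocentre is touched.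

Step 4
Reactants: 6 diethyl (2R,3R,4R,5S)-3,4-bis(2-methyl-1,3-dioxolan-2-yl)pyrrolidine-2,5-dicarboxylate
Product: 8 diethyl (1R,2S,3R,4R)-3,4-bis(2-methyl-1,3-dioxolan-2-yl)cyclobutane-1,2-dicarboxylate, via isodiazene 7 (not isolated)
Conditions: PhI(OH)OTs (2.5 equiv), NH2CO2NH4 (8 equiv), CF3CH2OH, 80 °C
Reagents that add atoms: ammonium carbamate NC(=O)[O-].[NH4+] (its nitrogen is held by 7 only and leaves as N2)
Why: PhI(OH)OTs and ammonia form an electrophilic iodonitrene that transfers nitrogen to the pyrrolidine nitrogen and, after loss of PhI, gives the 1,1-diazene 7, which loses N2 to a singlet 1,4-biradical whose two ester-stabilised radical carbons (the former C2 and C5) couple. The closest known reaction type is the nitrogen-deletion ring contraction of polysubstituted pyrrolidines to cyclobutanes through isodiazenes. The four-membered ring closes by radical–radical recombination within the 1,4-biradical, the other three ring bonds being carried over from the pyrrolidine. No new stereocentre is created: C1 and C2 should keep the pyrrolidine configuration (cis diester) because collapse of the singlet biradical is faster than bond rotation, C3 and C4 are untouched, and any leakage at C1 or C2 is harmless because step 5 equilibrates these centres. The selectivity needed is C–C coupling over β-scission of the biradical into two acrylate molecules and over oxidation elsewhere; the ester groups at both radical ends ease N2 loss and the short-lived singlet should couple at once. The ketals remove the enolisable 1,4-diketone that would otherwise react with ammonia or with the trivalent iodine reagent.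

Step 5
Reactants: 8 diethyl (1R,2S,3R,4R)-3,4-bis(2-methyl-1,3-dioxolan-2-yl)cyclobutane-1,2-dicarboxylate
Product: 9 diethyl (1S,2S,3R,4R)-3,4-bis(2-methyl-1,3-dioxolan-2-yl)cyclobutane-1,2-dicarboxylate
Conditions: NaOEt (0.3 equiv), EtOH, 23 → 50 °C
Reagents that add atoms: none
Why: Base-mediated epimerisation through the ester enolate under thermodynamic control: the C1 ester of 8 is cis to both neighbours, so reversible deprotonation should drain the material into the all-trans isomer, while C3 and C4 carry no acidifying group and keep the configuration set in step 2.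

Step 6
Reactants: 9 diethyl (1S,2S,3R,4R)-3,4-bis(2-methyl-1,3-dioxolan-2-yl)cyclobutane-1,2-dicarboxylate
Product: 10 [(1R,2R,3S,4S)-3,4-bis(2-methyl-1,3-dioxolan-2-yl)cyclobutane-1,2-diyl]dimethanol
Conditions: LiAlH4 (3 equiv), THF, 0 → 23 °C; aqueous NaOH work-up
Reagents that add atoms: none
Why: Hydride reduction of both esters to primary alcohols with LiAlH4; the ketals are inert to hydride and the trans arrangement rules out lactone formation on the way.

Step 7
Reactants: 10 [(1R,2R,3S,4S)-3,4-bis(2-methyl-1,3-dioxolan-2-yl)cyclobutane-1,2-diyl]dimethanol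
Product: 12 (1R,2R,3S,4S)-1,2-bis(azidomethyl)-3,4-bis(2-methyl-1,3-dioxolan-2-yl)cyclobutane, via bis-mesylate 11 (not isolated)
Conditions: MsCl (2.5 equiv), Et3N (3 equiv), CH2Cl2, 0 °C; then NaN3 (4 equiv), DMF, 60 °C
Reagents that add atoms: methanesulfonyl chloride CS(=O)(=O)Cl (atoms held by 11 only); sodium azide [Na+].[N-]=[N+]=[N-]
Why: Sulfonate formation followed by SN2 displacement with azide at the two primary carbons; the trans relation of the arms prevents ring closure between them and no ring centre is involved.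

Step 8
Reactants: 12 (1R,2R,3S,4S)-1,2-bis(azidomethyl)-3,4-bis(2-methyl-1,3-dioxolan-2-yl)cyclobutane; 13 4-bromo-2-(trichloroacetyl)-1H-pyrrole (two molecules per molecule of 12)
Product: 15 N,N'-{[(1R,2R,3S,4S)-3,4-bis(2-methyl-1,3-dioxolan-2-yl)cyclobutane-1,2-diyl]bis(methylene)}bis(4-bromo-1H-pyrrole-2-carboxamide), via diamine 14 (not isolated)
Conditions: H2 (1 atm), Pd/C (10 wt %), MeOH, 23 °C; filtered; then 13 (2.1 equiv), MeCN, 23 °C
Reagents that add atoms: 4-bromo-2-(trichloroacetyl)-1H-pyrrole O=C(c1cc(Br)c[nH]1)C(Cl)(Cl)Cl (the second molecule of 13; one molecule is used per amine)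
Why: Catalytic hydrogenation of the azides to the primary amines, then amide formation in which each of the two amines takes the acyl group of one molecule of the trichloromethyl ketone 13 (haloform-type cleavage with loss of chloroform), which needs no pyrrole N-protection; the aryl bromide enters only after the hydrogenation.

Step 9
Reactants: 15 N,N'-{[(1R,2R,3S,4S)-3,4-bis(2-methyl-1,3-dioxolan-2-yl)cyclobutane-1,2-diyl]bis(methylene)}bis(4-bromo-1H-pyrrole-2-carboxamide)
Product: 16 N,N'-{[(1R,2R,3S,4S)-3,4-diacetylcyclobutane-1,2-diyl]bis(methylene)}bis(4-bromo-1H-pyrrole-2-carboxamide)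
Conditions: TsOH·H2O (0.2 equiv), THF/H2O (4:1), 50 °C
Reagents that add atoms: water O
Why: Acid-catalysed acetal hydrolysis; the acylpyrroles and amides tolerate dilute aqueous acid, and the all-trans diketone is the stable configuration, so enolisation at the ring carbons does no harm.

Step 10
Reactants: 16 N,N'-{[(1R,2R,3S,4S)-3,4-diacetylcyclobutane-1,2-diyl]bis(methylene)}bis(4-bromo-1H-pyrrole-2-carboxamide)
Product: 17 N,N'-{[(1R,2R,3S,4S)-3,4-bis(2-chloroacetyl)cyclobutane-1,2-diyl]bis(methylene)}bis(4-bromo-1H-pyrrole-2-carboxamide)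
Conditions: BnMe3N+ ICl2− (4.4 equiv), THF, 60 °C
Reagents that add atoms: benzyltrimethylammonium dichloroiodate C[N+](C)(C)Cc1ccccc1.Cl[I-]Cl
Why: Electrophilic α-chlorination of the methyl ketones through the less hindered methyl-side enol with the mild dichloroiodate salt, which should leave the bromopyrroles and the ring methine positions untouched.

Step 11
Reactants: 17 N,N'-{[(1R,2R,3S,4S)-3,4-bis(2-chloroacetyl)cyclobutane-1,2-diyl]bis(methylene)}bis(4-bromo-1H-pyrrole-2-carboxamide)
Product: 19 N,N'-{[(1R,2R,3S,4S)-3,4-bis(2-aminoacetyl)cyclobutane-1,2-diyl]bis(methylene)}bis(4-bromo-1H-pyrrole-2-carboxamide) dihydrochloride, via bis-diformylamide 18 (not isolated)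
Conditions: NaN(CHO)2 (2.5 equiv), MeCN, 35 °C; then HCl, MeOH, 23 °C
Reagents that add atoms: sodium diformylamide [Na+].O=C[N-]C=O; hydrogen chloride Cl
Why: Gabriel-type SN2 displacement of the α-chloro ketones by diformylamide, then acid methanolysis of the formyl groups, should give the primary α-amino ketones as their stable hydrochlorides without over-alkylation or self-condensation.

Step 12
Reactants: 19 N,N'-{[(1R,2R,3S,4S)-3,4-bis(2-aminoacetyl)cyclobutane-1,2-diyl]bis(methylene)}bis(4-bromo-1H-pyrrole-2-carboxamide) dihydrochloride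
Product: 20 sceptrin, N,N'-{[(1R,2R,3S,4S)-3,4-bis(2-amino-1H-imidazol-5-yl)cyclobutane-1,2-diyl]bis(methylene)}bis(4-bromo-1H-pyrrole-2-carboxamide)
Conditions: H2NCN (10 equiv), H2O, pH 4.5, 95 °C; then aq. NaOH (2.0 equiv), 0 °C, reversed-phase desalting
Reagents that add atoms: cyanamide NC#N
Why: Condensation of an α-amino ketone with cyanamide (guanylation of the amine, cyclisation of the guanidine onto the ketone, dehydration) should build both 2-aminoimidazole rings, the classical aminoimidazole synthesis; the all-trans ring centres are the stable ones and are not affected.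

**Compound list**

1 | glycine ethyl ester hydrochloride | Cl.NCC(=O)OCC | starting material
2 | ethyl glyoxylate (ethyl 2-oxoacetate) | O=CC(=O)OCC | starting material
3 | ethyl (E)-2-[(2-ethoxy-2-oxoethylidene)amino]acetate | CCOC(=O)/C=N/CC(=O)OCC | intermediate
4 | (E)-hex-3-ene-2,5-dione | CC(=O)/C=C/C(C)=O | starting material
5 | diethyl (2R,3R,4R,5S)-3,4-diacetylpyrrolidine-2,5-dicarboxylate (2,5-cis, 3,4-trans) | CC(=O)[C@H]1[C@H](C(=O)OCC)N[C@H](C(=O)OCC)[C@@H]1C(C)=O | intermediate
6 | diethyl (2R,3R,4R,5S)-3,4-bis(2-methyl-1,3-dioxolan-2-yl)pyrrolidine-2,5-dicarboxylate | CC1(OCCO1)[C@H]2[C@H](C(=O)OCC)N[C@H](C(=O)OCC)[C@@H]2C3(C)OCCO3 | intermediate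
7 | 1,1-diazene (isodiazene) of 6, N-nitrene on the pyrrolidine nitrogen, (2R,3R,4R,5S) | CC1(OCCO1)[C@H]2[C@H](C(=O)OCC)[N+](=[N-])[C@H](C(=O)OCC)[C@@H]2C3(C)OCCO3 | intermediate (not isolated)
8 | diethyl (1R,2S,3R,4R)-3,4-bis(2-methyl-1,3-dioxolan-2-yl)cyclobutane-1,2-dicarboxylate (1,2-cis diester, 3,4-trans) | CC1(OCCO1)[C@H]2[C@H](C(=O)OCC)[C@H](C(=O)OCC)[C@@H]2C3(C)OCCO3 | intermediate
9 | diethyl (1S,2S,3R,4R)-3,4-bis(2-methyl-1,3-dioxolan-2-yl)cyclobutane-1,2-dicarboxylate (all-trans) | CC1(OCCO1)[C@H]2[C@H](C(=O)OCC)[C@@H](C(=O)OCC)[C@@H]2C3(C)OCCO3 | intermediate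
10 | [(1R,2R,3S,4S)-3,4-bis(2-methyl-1,3-dioxolan-2-yl)cyclobutane-1,2-diyl]dimethanol | CC1(OCCO1)[C@H]2[C@H](CO)[C@@H](CO)[C@@H]2C3(C)OCCO3 | intermediate
11 | [(1R,2R,3S,4S)-3,4-bis(2-methyl-1,3-dioxolan-2-yl)cyclobutane-1,2-diyl]bis(methylene) dimethanesulfonate | CC1(OCCO1)[C@H]2[C@H](COS(C)(=O)=O)[C@@H](COS(C)(=O)=O)[C@@H]2C3(C)OCCO3 | intermediate (not isolated)
12 | (1R,2R,3S,4S)-1,2-bis(azidomethyl)-3,4-bis(2-methyl-1,3-dioxolan-2-yl)cyclobutane | CC1(OCCO1)[C@H]2[C@H](CN=[N+]=[N-])[C@@H](CN=[N+]=[N-])[C@@H]2C3(C)OCCO3 | intermediate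
13 | 4-bromo-2-(trichloroacetyl)-1H-pyrrole | O=C(c1cc(Br)c[nH]1)C(Cl)(Cl)Cl | starting material
14 | [(1R,2R,3S,4S)-3,4-bis(2-methyl-1,3-dioxolan-2-yl)cyclobutane-1,2-diyl]dimethanamine | CC1(OCCO1)[C@H]2[C@H](CN)[C@@H](CN)[C@@H]2C3(C)OCCO3 | intermediate (not isolated)
15 | N,N'-{[(1R,2R,3S,4S)-3,4-bis(2-methyl-1,3-dioxolan-2-yl)cyclobutane-1,2-diyl]bis(methylene)}bis(4-bromo-1H-pyrrole-2-carboxamide) | CC1(OCCO1)[C@H]2[C@H](CNC(=O)c3cc(Br)c[nH]3)[C@@H](CNC(=O)c3cc(Br)c[nH]3)[C@@H]2C4(C)OCCO4 | intermediate
16 | N,N'-{[(1R,2R,3S,4S)-3,4-diacetylcyclobutane-1,2-diyl]bis(methylene)}bis(4-bromo-1H-pyrrole-2-carboxamide) | CC(=O)[C@H]1[C@H](CNC(=O)c2cc(Br)c[nH]2)[C@@H](CNC(=O)c2cc(Br)c[nH]2)[C@@H]1C(C)=O | intermediate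
17 | N,N'-{[(1R,2R,3S,4S)-3,4-bis(2-chloroacetyl)cyclobutane-1,2-diyl]bis(methylene)}bis(4-bromo-1H-pyrrole-2-carboxamide) | ClCC(=O)[C@H]1[C@H](CNC(=O)c2cc(Br)c[nH]2)[C@@H](CNC(=O)c2cc(Br)c[nH]2)[C@@H]1C(=O)CCl | intermediate
18 | N,N'-{[(1R,2R,3S,4S)-3,4-bis[2-(diformylamino)acetyl]cyclobutane-1,2-diyl]bis(methylene)}bis(4-bromo-1H-pyrrole-2-carboxamide) | O=CN(C=O)CC(=O)[C@H]1[C@H](CNC(=O)c2cc(Br)c[nH]2)[C@@H](CNC(=O)c2cc(Br)c[nH]2)[C@@H]1C(=O)CN(C=O)C=O | intermediate (not isolated)
19 | N,N'-{[(1R,2R,3S,4S)-3,4-bis(2-aminoacetyl)cyclobutane-1,2-diyl]bis(methylene)}bis(4-bromo-1H-pyrrole-2-carboxamide) dihydrochloride | NCC(=O)[C@H]1[C@H](CNC(=O)c2cc(Br)c[nH]2)[C@@H](CNC(=O)c2cc(Br)c[nH]2)[C@@H]1C(=O)CN.Cl.Cl | intermediate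
20 | sceptrin | Nc1ncc([C@H]2[C@H](CNC(=O)c3cc(Br)c[nH]3)[C@@H](CNC(=O)c3cc(Br)c[nH]3)[C@@H]2c2cnc(N)[nH]2)[nH]1 | target

**Count and risks**

Total step count: 12. Longest linear sequence: 12 steps (from 1 and 2 to 20).

Steps most likely to fail, riskiest first:

Step 4. The 1,4-biradical may undergo β-scission into two acrylate molecules instead of coupling, or nitrogen transfer to the hindered, electron-poor pyrrolidine nitrogen may stay incomplete. The fallback separates N–N bond formation from diazene generation, so that N2 is lost at low temperature, where coupling should win over fragmentation. It sets out from 6 and comes back at 8. Treating 6 with tert-butyl nitrite in CH2Cl2 at 23 °C should give diethyl (2R,3R,4R,5S)-3,4-bis(2-methyl-1,3-dioxolan-2-yl)-1-nitrosopyrrolidine-2,5-dicarboxylate F1. Reduction of the N–N=O group with Zn dust in AcOH/MeOH at 0 °C should give diethyl (2R,3R,4R,5S)-1-amino-3,4-bis(2-methyl-1,3-dioxolan-2-yl)pyrrolidine-2,5-dicarboxylate F2. Oxidation of this hydrazine with tert-butyl hypochlorite and Et3N in THF at −78 °C should generate 7, which on warming loses N2 and should give 8.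

Step 2. Enantiofacial discrimination may be poor, because both ylide termini carry the same ester and the catalyst must tell the chelated end from the free one; the imine may also add to itself. The fallback gives up catalyst control and resolves instead. It sets out from 3 and 4 and comes back at 5. Cycloaddition with AgOAc (5 mol %) and Et3N in toluene at 0 °C should give racemic diethyl (2R*,3R*,4R*,5S*)-3,4-diacetylpyrrolidine-2,5-dicarboxylate F3 as a single diastereomer, and preparative chromatography on a chiral stationary phase then separates 5 from its enantiomer.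

Step 3. Acid may cause cyclodehydration of the 1,4-diketone to a fused furan, or epimerisation by retro-Mannich ring opening. The fallback moves the ring contraction in front of the protection, so that the ketones are masked only on the cyclobutane, where no furan can form and no amine is left. It sets out from 5 and comes back at 8. Nitrogen deletion of 5 with N-(benzyloxy)-N-(pivaloyloxy)-4-(trifluoromethyl)benzamide in THF at 45 °C, an ammonia-free route to the isodiazene that tolerates ketones, should give diethyl (1R,2S,3R,4R)-3,4-diacetylcyclobutane-1,2-dicarboxylate F4. Acetalisation with ethylene glycol and TsOH in benzene with azeotropic removal of water should then give 8; any equilibration at the ester-bearing carbon on the way is harmless in view of step 5.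

**Further compounds**

F1 | step 4 | diethyl (2R,3R,4R,5S)-3,4-bis(2-methyl-1,3-dioxolan-2-yl)-1-nitrosopyrrolidine-2,5-dicarboxylate | CC1(OCCO1)[C@H]2[C@H](C(=O)OCC)N(N=O)[C@H](C(=O)OCC)[C@@H]2C3(C)OCCO3
F2 | step 4 | diethyl (2R,3R,4R,5S)-1-amino-3,4-bis(2-methyl-1,3-dioxolan-2-yl)pyrrolidine-2,5-dicarboxylate | CC1(OCCO1)[C@H]2[C@H](C(=O)OCC)N(N)[C@H](C(=O)OCC)[C@@H]2C3(C)OCCO3
F3 | step 2 | racemic diethyl (2R*,3R*,4R*,5S*)-3,4-diacetylpyrrolidine-2,5-dicarboxylate (1:1 mixture of 5 and its enantiomer) | CC(=O)[C@H]1[C@H](C(=O)OCC)N[C@H](C(=O)OCC)[C@@H]1C(C)=O.CC(=O)[C@@H]1[C@@H](C(=O)OCC)N[C@@H](C(=O)OCC)[C@H]1C(C)=O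
F4 | step 3 | diethyl (1R,2S,3R,4R)-3,4-diacetylcyclobutane-1,2-dicarboxylate | CC(=O)[C@H]1[C@H](C(=O)OCC)[C@H](C(=O)OCC)[C@@H]1C(C)=O
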